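The plan rests on the 1,3-dioxygenated array across the spiro carbon: the cyclohexane C(CH3)–OH carbon and the cyclopentane CH–OH carbon both flank the quaternary centre shared by the two rings, which is the signature of a semipinacol ring expansion of a 2,3-epoxy alcohol. The precursor is an epoxycyclohexane built from (S)-carvone, carrying a 1-hydroxycyclobutyl group on one epoxide carbon and a methyl group on the other. One Lewis acid operation shifts a cyclobutane bond to the epoxide carbon, which enlarges the four-membered ring to the spiro cyclopentanone, creates the quaternary centre with inversion and unveils the tertiary alcohol. A temporary cis-fused lactone on the cyclopentane then receives the trienyl chain by aldol condensation.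

Key step: step 6

Assumption: the enal geometry of the target (formyl group cis to the ring carbon that carries the hydroxypropyl chain) is taken to be the thermodynamically preferred geometry of that tetrasubstituted alkene.

Step 1
Reactants: 1 (S)-(+)-carvone; 2 allyl bromide
Product: 4 trans-6-allylcarvone [(5S,6R)-6-allyl-2-methyl-5-(prop-1-en-2-yl)cyclohex-2-en-1-one], via lithium dienolate 3 (not isolated)
Conditions: LiN(iPr)2 (1.05 equiv), THF, −78 °C; then allyl bromide, −78 → −20 °C
Reagents that add atoms: none
Why: Kinetic deprotonation at the alpha-prime methylene gives the cross-conjugated lithium dienolate, and its enolate alkylation by the allylic bromide should take place on the face away from the neighbouring isopropenyl group, which sets the new centre trans to it without touching the carvone centre.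

Step 2
Reactants: 4 trans-6-allylcarvone
Product: 6 tetrasubstituted enol triflate [trans-6-allyl-2-methyl-5-(prop-1-en-2-yl)cyclohex-1-en-1-yl trifluoromethanesulfonate], via lithium enolate 5 (not isolated)
Conditions: LiBH(s-Bu)3 (1.05 equiv), THF, −78 °C; then PhNTf2, −78 °C → rt
Reagents that add atoms: N-phenylbis(trifluoromethanesulfonimide), O=S(=O)(N(c1ccccc1)S(=O)(=O)C(F)(F)F)C(F)(F)F
Why: LiBH(s-Bu)3 adds hydride in conjugate fashion to the beta-unsubstituted enone and the regiodefined enolate is trapped on oxygen by the triflimide (conjugate reduction–enolate triflation), which fixes the double bond between the former carbonyl carbon and the methyl-bearing carbon while both stereocentres stay untouched under the aprotic conditions.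

Step 3
Reactants: 6 enol triflate
Product: 7 alkenylstannane [trimethyl(trans-6-allyl-2-methyl-5-(prop-1-en-2-yl)cyclohex-1-en-1-yl)stannane]
Conditions: Me3SnSnMe3 (1.5 equiv), Pd(PPh3)4 (5 mol %), LiCl (6 equiv), THF, 65 °C
Reagents that add atoms: hexamethylditin, C[Sn](C)(C)[Sn](C)(C)C
Why: Palladium-catalysed coupling of an enol triflate with a distannane (Stille-type stannylation, LiCl assisting transmetalation) replaces the triflate by trimethylstannyl at the same carbon and is known for 2,6-disubstituted cyclohexenyl triflates.

Step 4
Reactants: 7 alkenylstannane; 8 cyclobutanone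
Product: 10 1-(cyclohexenyl)cyclobutanol [1-(trans-6-allyl-2-methyl-5-(prop-1-en-2-yl)cyclohex-1-en-1-yl)cyclobutan-1-ol], via alkenyllithium 9 (not isolated)
Conditions: MeLi (1.1 equiv), THF, −78 → −20 °C; then cyclobutanone, −78 °C; H2O quench
Reagents that add atoms: none
Why: Tin–lithium exchange gives the hindered alkenyllithium, which should undergo 1,2-addition to the small, strained cyclobutanone faster than it deprotonates it, and no stereocentre arises because the carbinol carbon carries two identical ring arms.

Step 5
Reactants: 10 1-(cyclohexenyl)cyclobutanol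
Product: 11 epoxy cyclobutanol (epoxide oxygen cis to the allyl group and trans to the isopropenyl group)
Conditions: VO(acac)2 (5 mol %), tBuOOH (1.5 equiv, decane), CH2Cl2, 0 °C → rt
Reagents that add atoms: tert-butyl hydroperoxide, CC(C)(C)OO
Why: Vanadium-catalysed hydroxyl-directed epoxidation of an allylic alcohol selects the tetrasubstituted double bond over the allyl and isopropenyl groups, and in the trans-diaxial half-chair (enforced by allylic 1,2-strain between the cyclobutanol and a pseudoequatorial allyl group) the axial isopropenyl group sits 1,3-syn-axial over one face of the carbinol-bearing alkene carbon, so oxygen should be delivered to the opposite face, cis to the allyl group.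

Step 6
Reactants: 11 epoxy cyclobutanol
Product: 12 spiro[4.5] beta-hydroxy ketone [10-allyl-6-hydroxy-6-methyl-9-(prop-1-en-2-yl)spiro[4.5]decan-1-one]
Conditions: BF3·OEt2 (0.2 equiv), CH2Cl2, −78 → −40 °C
Reagents that add atoms: none
Why: BF3 binds the epoxide oxygen and, as the C–O bond at the carbinol-bearing ring carbon loosens, the cyclobutane C–C bond lying antiperiplanar to it migrates from the carbinol carbon to that ring carbon while the hydroxyl oxygen becomes the carbonyl, a concerted 1,2-alkyl shift. The closest known reaction type is the Lewis acid semipinacol rearrangement of 2,3-epoxy alcohols in its cyclobutanol form, which gives spirocyclic beta-hydroxy cyclopentanones. The five-membered ring arises by enlargement of the cyclobutane through the migrating bond, so no ring is formed by cyclisation and the cyclohexane is untouched. The spiro carbon is set by inversion at the migration terminus and therefore follows the epoxide face fixed in step 5, whereas the methyl-bearing carbon keeps its C–O bond and its configuration and emerges as the tertiary alcohol on the face of the allyl group. The step needs opening at the carbinol-bearing epoxide carbon and not at the methyl-bearing one: release of cyclobutane strain together with carbonyl formation secures this, the two cyclobutane bonds are equivalent so no regiochemical question arises, and low temperature with substoichiometric Lewis acid keeps the allyl and isopropenyl groups out of cation–olefin side reactions.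

Step 7
Reactants: 12 spiro beta-hydroxy ketone
Product: 13 trimethylsilyl ether of 12
Conditions: TMSOTf (1.3 equiv), 2,6-lutidine (2 equiv), CH2Cl2, −78 °C
Reagents that add atoms: trimethylsilyl trifluoromethanesulfonate, C[Si](C)(C)OS(=O)(=O)C(F)(F)F
Why: Silylation of the hindered tertiary alcohol with a silyl triflate and a non-nucleophilic base masks the aldol hydroxyl, so that the strongly basic next step cannot set off retro-aldol cleavage of the bond between the spiro carbon and the carbinol carbon.

Step 8
Reactants: 13 trimethylsilyl ether; 14 methyl bromoacetate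
Product: 17 hydroxy keto ester (methyl acetate arm on the cyclopentanone alpha-carbon), via lithium enolate 15 (not isolated), via trimethylsilyl keto ester 16 (not isolated)
Conditions: LiN(iPr)2 (1.1 equiv), THF, −78 °C; then BrCH2CO2Me, DMPU, −78 → −30 °C; then 1 M HCl, THF, 0 °C
Reagents that add atoms: none
Why: The spiro carbon leaves the ketone a single enolisable position, so only one enolate can form, and its alkylation by the alpha-bromo ester (enolate alkylation) should occur on the ring face away from the fully substituted C(CH3)(OSiMe3) neighbour of the spiro centre, that is on the side of the allyl-bearing carbon, after which dilute acid removes the labile tertiary silyl ether; the new centre remains epimerisable should equilibration be needed.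

Step 9
Reactants: 17 hydroxy keto ester
Product: 19 cis-fused spiro gamma-lactone (tertiary hydroxyl free), via dihydroxy ester 18 (not isolated)
Conditions: Me4NBH(OAc)3 (5 equiv), MeCN/AcOH (1:1), −30 → 0 °C; then camphorsulfonic acid (cat.), CH2Cl2, rt
Reagents that add atoms: none
Why: The tertiary hydroxyl exchanges onto boron and hands hydride intramolecularly to the ketone face on its own side (Evans–Saksena directed reduction), which places the new secondary hydroxyl cis to the acetate arm, and acid-catalysed lactonisation then closes the gamma-lactone, a closure open only to the cis hydroxy ester so that any epimer at the arm-bearing carbon stays behind as an open hydroxy ester.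

Step 10
Reactants: 19 spiro lactone
Product: 21 hydroxypropyl lactone, via catechol boronate 20 (not isolated)
Conditions: catecholborane (3 equiv), RhCl(PPh3)3 (3 mol %), THF, 0 °C → rt; then NaBO3·4H2O, THF/H2O, rt
Reagents that add atoms: sodium perborate, [Na+].[Na+].O[B-]1(O)OO[B-](O)(O)OO1
Why: Rhodium-catalysed hydroboration with catecholborane is strongly selective for the monosubstituted allyl double bond over the hindered 1,1-disubstituted isopropenyl group and does not reduce the lactone, and perborate oxidation of the primary boronate gives the anti-Markovnikov alcohol.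

Step 11
Reactants: 21 hydroxypropyl lactone
Product: 22 pivalate
Conditions: PivCl (1.3 equiv), pyridine, DMAP (cat.), CH2Cl2, 0 °C
Reagents that add atoms: pivaloyl chloride, CC(C)(C)C(=O)Cl
Why: Acylation with the bulky acid chloride occurs only at the primary hydroxyl because the tertiary alcohol is far too hindered, and the pivalate is chosen because it withstands the later enolate step and is removed by the same hydride that opens the lactone.

Step 12
Reactants: 22 pivalate
Product: 24 2-substituted acrolein (ring CH–C(=CH2)CHO), via allylic alcohol 23 (not isolated)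
Conditions: SeO2 (0.5 equiv), tBuOOH (3 equiv), CH2Cl2, rt; then MnO2 (excess), CH2Cl2, rt
Reagents that add atoms: tert-butyl hydroperoxide, CC(C)(C)OO
Why: Selenium dioxide allylic oxidation (ene reaction then 2,3-sigmatropic shift, Riley oxidation) should functionalise the methyl group of the isopropenyl unit, the flanked ring methine being the less accessible allylic position, and MnO2 carries the 2-substituted allylic alcohol on to the acrolein.

Step 13
Reactants: 24 2-substituted acrolein
Product: 25 tetrasubstituted enal (ring C=C(CH3)CHO, formyl cis to the ring carbon bearing the pivaloyloxypropyl chain)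
Conditions: RhCl3·3H2O (10 mol %), EtOH, 70 °C
Reagents that add atoms: none
Why: A rhodium hydride formed in ethanol adds to the methylene terminus and beta-hydride elimination from the ring methine moves the double bond into the tetrasubstituted conjugated position (transition-metal-catalysed isomerisation of an alpha-methylene carbonyl compound), which erases the carvone stereocentre, and the reversible process should settle on the geometry with the flat formyl group beside the substituted ring carbon and the methyl group beside the ring CH2.

Step 14
Reactants: 25 tetrasubstituted enal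
Product: 26 dioxolane-masked enal lactone
Conditions: HOCH2CH2OH (10 equiv), PPTS (10 mol %), benzene, reflux (Dean–Stark)
Reagents that add atoms: ethylene glycol, OCCO
Why: Acid-catalysed acetalisation with azeotropic removal of water masks the formyl group as a dioxolane that survives amide base and hydride, and the fully substituted beta-carbon rules out conjugate addition of the diol.

Step 15
Reactants: 27 (E)-pent-2-en-4-yn-1-ol; 28 prenyl bromide
Product: 30 (2E,4E)-4,8-dimethylnona-2,4,7-trien-1-ol, via alkenylalane 29 (not isolated)
Conditions: AlMe3 (3 equiv), Cp2ZrCl2 (0.25 equiv), ClCH2CH2Cl, 0 °C → rt; then prenyl bromide, Pd(PPh3)4 (3 mol %), THF, rt; dilute aq. HCl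
Reagents that add atoms: trimethylaluminium, C[Al](C)C
Why: Zirconium-catalysed syn-methylalumination of the terminal alkyne (Negishi carboalumination) places methyl on the internal carbon and aluminium cis to it, and palladium-catalysed cross-coupling of the alkenylalane with the allylic bromide at its primary carbon proceeds with retention, giving the 4E trisubstituted alkene beside the 2E alkene already present.

Step 16
Reactants: 30 trienol
Product: 31 (2E,4E)-4,8-dimethylnona-2,4,7-trienal
Conditions: MnO2 (excess), CH2Cl2, rt
Reagents that add atoms: none
Why: MnO2 oxidises the dienylic primary alcohol chemoselectively to the conjugated aldehyde without disturbing alkene geometry.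

Step 17
Reactants: 26 dioxolane lactone; 31 trienal
Product: 33 aldol adduct (beta-hydroxy lactone, diastereomer mixture at the two new centres), via dilithio enolate 32 (not isolated)
Conditions: LiN(iPr)2 (2.2 equiv), THF, −78 °C; then 31, −78 °C; AcOH/THF quench
Reagents that add atoms: none
Why: Two equivalents of amide base give the tertiary alkoxide and the lactone enolate, which adds 1,2 to the unsaturated aldehyde at low temperature (aldol addition), and the configuration of the two new centres is irrelevant because both become trigonal in the next step.

Step 18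
Reactants: 33 aldol adduct
Product: 35 (E)-alkylidene lactone carrying the full trienyl chain, via allylic acetate 34 (not isolated)
Conditions: Ac2O (1.5 equiv), Et3N, DMAP (cat.), CH2Cl2, 0 °C; then DBU, rt
Reagents that add atoms: none
Why: Acetylation of the secondary aldol hydroxyl (the tertiary one is inert) followed by base-induced E1cB elimination gives the conjugated alkylidene lactone, and this pathway should favour the E isomer, in which the dienyl chain points away from the lactone carbonyl.

Step 19
Reactants: 35 (E)-alkylidene lactone
Product: 36 tetraol with the enal still masked as dioxolane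
Conditions: iBu2AlH (7 equiv), CH2Cl2, −78 → −20 °C; aq. potassium sodium tartrate
Reagents that add atoms: none
Why: iBu2AlH reduces the alkylidene lactone in 1,2-fashion through the lactol to the allylic primary alcohol and the ring secondary alcohol and cleaves the pivalate in the same operation, while the dioxolane and the alkenes should be inert at low temperature.

Step 20
Reactants: 36 tetraol acetal
Product: 37 target CNP0261841.1
Conditions: PPTS (0.2 equiv), acetone/H2O (10:1), rt
Reagents that add atoms: water, O
Why: The acetal of a conjugated aldehyde hydrolyses through a stabilised oxocarbenium ion under very mild acid, conditions chosen so that the ionisable trienyl carbinol and the tertiary alcohol should not be affected.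

Compound list
1 | (S)-(+)-carvone | CC1=CC[C@@H](CC1=O)C(C)=C | starting material
2 | allyl bromide | C=CCBr | starting material
3 | lithium dienolate of carvone, deprotonated at C6 (not isolated) | CC1=CC[C@@H](C=C1O[Li])C(C)=C | intermediate
4 | trans-6-allylcarvone, (5S,6R)-6-allyl-2-methyl-5-(prop-1-en-2-yl)cyclohex-2-en-1-one | O=C1[C@H](CC=C)[C@@H](C(C)=C)CC=C1C | intermediate
5 | lithium trans-6-allyl-2-methyl-5-(prop-1-en-2-yl)cyclohex-1-en-1-olate (not isolated) | CC1=C(O[Li])[C@H](CC=C)[C@@H](C(C)=C)CC1 | intermediate
6 | trans-6-allyl-2-methyl-5-(prop-1-en-2-yl)cyclohex-1-en-1-yl trifluoromethanesulfonate | CC1=C(OS(=O)(=O)C(F)(F)F)[C@H](CC=C)[C@@H](C(C)=C)CC1 | intermediate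
7 | trimethyl[trans-6-allyl-2-methyl-5-(prop-1-en-2-yl)cyclohex-1-en-1-yl]stannane | CC1=C([Sn](C)(C)C)[C@H](CC=C)[C@@H](C(C)=C)CC1 | intermediate
8 | cyclobutanone | O=C1CCC1 | starting material
9 | trans-6-allyl-2-methyl-5-(prop-1-en-2-yl)cyclohex-1-en-1-yllithium (not isolated) | CC1=C([Li])[C@H](CC=C)[C@@H](C(C)=C)CC1 | intermediate
10 | 1-[trans-6-allyl-2-methyl-5-(prop-1-en-2-yl)cyclohex-1-en-1-yl]cyclobutan-1-ol | CC1=C(C2(O)CCC2)[C@H](CC=C)[C@@H](C(C)=C)CC1 | intermediate
11 | 1-[2-allyl-6-methyl-3-(prop-1-en-2-yl)-7-oxabicyclo[4.1.0]heptan-1-yl]cyclobutan-1-ol, epoxide oxygen cis to allyl and trans to isopropenyl | C[C@@]12O[C@]1(C3(O)CCC3)[C@H](CC=C)[C@@H](C(C)=C)CC2 | intermediate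
12 | 10-allyl-6-hydroxy-6-methyl-9-(prop-1-en-2-yl)spiro[4.5]decan-1-one; on the cyclohexane the hydroxyl, the allyl group and the bond to the carbonyl carbon lie on one face, the methyl group, the isopropenyl group and the bond to the cyclopentane CH2 on the other | C1CC[C@]2([C@H](CC=C)[C@@H](C(C)=C)CC[C@]2(C)O)C1=O | intermediate
13 | O-trimethylsilyl ether of 12 | C1CC[C@]2([C@H](CC=C)[C@@H](C(C)=C)CC[C@]2(C)O[Si](C)(C)C)C1=O | intermediate
14 | methyl bromoacetate | COC(=O)CBr | starting material
15 | lithium enolate of 13 (not isolated) | C=1CC[C@]2([C@H](CC=C)[C@@H](C(C)=C)CC[C@]2(C)O[Si](C)(C)C)C=1O[Li] | intermediate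
16 | methyl 2-[10-allyl-6-methyl-1-oxo-9-(prop-1-en-2-yl)-6-(trimethylsilyloxy)spiro[4.5]decan-2-yl]acetate (not isolated) | COC(=O)C[C@@H]1CC[C@]2([C@H](CC=C)[C@@H](C(C)=C)CC[C@]2(C)O[Si](C)(C)C)C1=O | intermediate
17 | methyl 2-[10-allyl-6-hydroxy-6-methyl-1-oxo-9-(prop-1-en-2-yl)spiro[4.5]decan-2-yl]acetate, ester arm on the cyclopentanone face turned to the allyl-bearing carbon C10 | COC(=O)C[C@@H]1CC[C@]2([C@H](CC=C)[C@@H](C(C)=C)CC[C@]2(C)O)C1=O | intermediate
18 | corresponding 1,6-dihydroxy ester, new C1 hydroxyl cis to the ester arm and on the C10 side (not isolated) | COC(=O)C[C@@H]1CC[C@]2([C@H](CC=C)[C@@H](C(C)=C)CC[C@]2(C)O)[C@@H]1O | intermediate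
19 | cis-fused gamma-lactone of 18 (lactone oxygen on C1, lactone CH2 on C2, both on the cyclopentane face turned to C10; allyl, isopropenyl and tertiary hydroxyl unchanged) | O=C1C[C@@H]2CC[C@]3([C@H](CC=C)[C@@H](C(C)=C)CC[C@]3(C)O)[C@@H]2O1 | intermediate
20 | catechol boronate at the terminal carbon of the former allyl group (not isolated) | O=C1C[C@@H]2CC[C@]3([C@H](CCCB4Oc5ccccc5O4)[C@@H](C(C)=C)CC[C@]3(C)O)[C@@H]2O1 | intermediate
21 | lactone with 3-hydroxypropyl chain in place of allyl | O=C1C[C@@H]2CC[C@]3([C@H](CCCO)[C@@H](C(C)=C)CC[C@]3(C)O)[C@@H]2O1 | intermediate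
22 | pivalate of 21 at the primary hydroxyl | O=C1C[C@@H]2CC[C@]3([C@H](CCCOC(=O)C(C)(C)C)[C@@H](C(C)=C)CC[C@]3(C)O)[C@@H]2O1 | intermediate
23 | 2-substituted allylic alcohol from oxidation of the isopropenyl methyl group (not isolated) | O=C1C[C@@H]2CC[C@]3([C@H](CCCOC(=O)C(C)(C)C)[C@@H](C(=C)CO)CC[C@]3(C)O)[C@@H]2O1 | intermediate
24 | 2-substituted acrolein, ring CH–C(=CH2)CHO | O=C1C[C@@H]2CC[C@]3([C@H](CCCOC(=O)C(C)(C)C)[C@@H](C(=C)C=O)CC[C@]3(C)O)[C@@H]2O1 | intermediate
25 | tetrasubstituted enal, ring C=C(CH3)CHO with formyl cis to the chain-bearing ring carbon | O=C1C[C@@H]2CC[C@]3([C@H](CCCOC(=O)C(C)(C)C)/C(=C(/C)C=O)CC[C@]3(C)O)[C@@H]2O1 | intermediate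
26 | 1,3-dioxolane of 25 | O=C1C[C@@H]2CC[C@]3([C@H](CCCOC(=O)C(C)(C)C)/C(=C(/C)C4OCCO4)CC[C@]3(C)O)[C@@H]2O1 | intermediate
27 | (E)-pent-2-en-4-yn-1-ol | C#C/C=C/CO | starting material
28 | prenyl bromide (1-bromo-3-methylbut-2-ene) | CC(C)=CCBr | starting material
29 | (1E,3E)-dienyl dimethylalane with O-dimethylaluminium alkoxide (not isolated) | C[Al](C)OC/C=C/C(C)=C/[Al](C)C | intermediate
30 | (2E,4E)-4,8-dimethylnona-2,4,7-trien-1-ol | OC/C=C/C(C)=C/CC=C(C)C | intermediate
31 | (2E,4E)-4,8-dimethylnona-2,4,7-trienal | O=C/C=C/C(C)=C/CC=C(C)C | intermediate
32 | dilithio species of 26: lactone enolate and tertiary alkoxide (not isolated) | [Li]OC1=C[C@@H]2CC[C@]3([C@H](CCCOC(=O)C(C)(C)C)/C(=C(/C)C4OCCO4)CC[C@]3(C)O[Li])[C@@H]2O1 | intermediate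
33 | aldol adduct, alpha-(1-hydroxytrienyl) lactone, mixture at the alpha-carbon and the carbinol carbon | O=C1C(C(O)/C=C/C(C)=C/CC=C(C)C)[C@@H]2CC[C@]3([C@H](CCCOC(=O)C(C)(C)C)/C(=C(/C)C4OCCO4)CC[C@]3(C)O)[C@@H]2O1 | intermediate
34 | acetate of 33 at the secondary carbinol (not isolated) | O=C1C(C(OC(C)=O)/C=C/C(C)=C/CC=C(C)C)[C@@H]2CC[C@]3([C@H](CCCOC(=O)C(C)(C)C)/C(=C(/C)C4OCCO4)CC[C@]3(C)O)[C@@H]2O1 | intermediate
35 | (E)-alkylidene lactone with the (E,E)-dimethylnonatrienylidene chain, pivalate and dioxolane in place | O=C1/C(=C/C=C/C(C)=C/CC=C(C)C)[C@@H]2CC[C@]3([C@H](CCCOC(=O)C(C)(C)C)/C(=C(/C)C4OCCO4)CC[C@]3(C)O)[C@@H]2O1 | intermediate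
36 | tetraol of the target skeleton with the enal as 1,3-dioxolane | CC(C)=CC/C=C(C)/C=C/C=C(/CO)[C@@H]1CC[C@]2([C@H](CCCO)/C(=C(/C)C3OCCO3)CC[C@]2(C)O)[C@@H]1O | intermediate
37 | CNP0261841.1 | CC(C)=CC/C=C(C)/C=C/C=C(/CO)[C@@H]1CC[C@]2([C@H](CCCO)/C(=C(/C)C=O)CC[C@]2(C)O)[C@@H]1O | target

Total step count: 20. Longest linear sequence: 18 steps (steps 1–14 and 17–20); steps 15–16 make the trienal separately.

Steps most likely to fail

1. Step 5. Oxygen transfer may show poor facial selectivity, because the pseudoaxial allyl group next to the carbinol-bearing alkene carbon competes with the axial isopropenyl group as the face-blocking element and the vanadium alkoxide can deliver from either rotamer. The fallback removes the directing hydroxyl and lets sterics alone steer the oxidant. Setting out from 10, silylation (TMSOTf, 2,6-lutidine, CH2Cl2, −78 °C) would give the trimethylsilyl ether F1. Dimethyldioxirane in acetone at −20 °C, a small undirected oxidant that reacts fastest at the tetrasubstituted alkene, should approach anti to the axial isopropenyl group and give the epoxy silyl ether F2. TiCl4 in CH2Cl2 at −78 °C would then trigger the same 1,2-shift on the silyl ether with loss of the silyl group, and the route is rejoined at 12.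

2. Step 13. The double-bond migration may stall, may settle on a mixture of enal geometries, or may be eroded by decarbonylation or acetal formation in hot ethanol. The fallback builds the tetrasubstituted alkene by elimination instead of migration. Setting out from 24, hydrogenation of the acrolein C=C (H2, Pd/C, EtOAc) would give the saturated alpha-methyl aldehyde F3. Alpha-bromination (Br2, dioxane/CH2Cl2, 0 °C) would give the tertiary alpha-bromo aldehyde F4. Dehydrobromination under equilibrating conditions (LiBr, Li2CO3, DMF, 110 °C) should deliver the more substituted conjugated enal, and the route is rejoined at 25.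

3. Step 8. The enolate alkylation may show poor facial discrimination, since the reacting carbon lies one atom away from the spiro centre; much material would then end up as the epimer that cannot lactonise in step 9. The fallback fixes the arm by ring constraint instead of enolate face selectivity. Setting out from 12, dehydrogenation with IBX (DMSO, 70 °C) would give the enone F5. Directed 1,2-reduction with Me4NBH(OAc)3 (MeCN/AcOH, −30 °C) would give the allylic diol F6 with the same carbinol configuration as in step 9. Bromoacetalisation of the secondary allylic hydroxyl (ethyl vinyl ether, NBS, CH2Cl2, −40 °C) would give the bromoacetal F7. Radical 5-exo cyclisation (Bu3SnH, AIBN, benzene, 80 °C; Ueno–Stork reaction) can only close cis and would give the bicyclic acetal F8, and oxidation with CrO3/H2SO4 in acetone at 0 °C would convert the acetal into the lactone, rejoining the route at 19.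

Further compounds
F1 | step 5 | trimethylsilyl ether of cyclobutanol 10 | CC1=C(C2(O[Si](C)(C)C)CCC2)[C@H](CC=C)[C@@H](C(C)=C)CC1
F2 | step 5 | epoxy silyl ether (epoxide oxygen cis to allyl) | C[C@@]12O[C@]1(C3(O[Si](C)(C)C)CCC3)[C@H](CC=C)[C@@H](C(C)=C)CC2
F3 | step 13 | saturated alpha-methyl aldehyde from 24 (mixture at the new centre) | O=C1C[C@@H]2CC[C@]3([C@H](CCCOC(=O)C(C)(C)C)[C@@H](C(C)C=O)CC[C@]3(C)O)[C@@H]2O1
F4 | step 13 | tertiary alpha-bromo aldehyde (mixture at the bromine-bearing centre) | O=C1C[C@@H]2CC[C@]3([C@H](CCCOC(=O)C(C)(C)C)[C@@H](C(C)(Br)C=O)CC[C@]3(C)O)[C@@H]2O1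
F5 | step 8 | spiro cyclopentenone from 12 | C1=CC[C@]2([C@H](CC=C)[C@@H](C(C)=C)CC[C@]2(C)O)C1=O
F6 | step 8 | allylic diol (cyclopentenol hydroxyl on the side of the allyl-bearing carbon) | C1=CC[C@]2([C@H](CC=C)[C@@H](C(C)=C)CC[C@]2(C)O)[C@@H]1O
F7 | step 8 | 2-bromo-1-ethoxyethyl acetal of the secondary hydroxyl of F6 | C1=CC[C@]2([C@H](CC=C)[C@@H](C(C)=C)CC[C@]2(C)O)[C@@H]1OC(CBr)OCC
F8 | step 8 | cis-fused bicyclic ethyl acetal (lactol ether of 19) | CCOC1C[C@@H]2CC[C@]3([C@H](CC=C)[C@@H](C(C)=C)CC[C@]3(C)O)[C@@H]2O1
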